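No rate constant lay before the meeting, so it argued from the readings of the dusk and dawn runs.

| flask | E | remark | time |
|---|---|---|---|
| dusk | 0.49 M | run made earlier |  |
| dawn | 0.73 M | run made earlier |  |
| flask | 0.98 M |  | 2.0 min |

| run | time / min | X / % | Z / % |
|---|---|---|---|
| dusk | 0.200 | 9.4 | 4.2 |
| dusk | 0.333 | 15.7 | 4.4 |
| dusk | 0.500 | 20.8 | 6.0 |
| dusk | 0.833 | 31.2 | 5.4 |
| dusk | 1.33 | 40.9 | 3.0 |
| dusk | 2.50 | 47.8 | 1.2 |
| dawn | 0.200 | 10.0 | 5.4 |
| dawn | 0.333 | 15.2 | 7.5 |
| dawn | 0.500 | 21.6 | 6.8 |
| dawn | 0.833 | 30.2 | 7.6 |
| dawn | 1.33 | 40.2 | 5.3 |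
| dawn | 2.50 | 47.7 | 3.2 |

(standard deviation of a reading: 0.5 percentage points)

- in percentages every species weighs as the E in it: one Z counts as two

* concentration of X at 2.0 min, in M
* concentration of Z at 2.0 min, in M
* concentration of L at 2.0 min, in M

The forecaster reported that X, in percent of the charge, ran alike in both runs within scatter, and carried that percentage over to the flask. It entered c(X) = 0.44 M, c(Z) = 0.032 M and c(L) = 0.4 M, and said of the last: “L is never measured, so it comes from the balance”.

Taking the minutes, I asked the meeting on which side of its curve X stands in the flask. Averaged over both runs, X gains, as a fraction of the charge, 0.198 min⁻¹ around 1.08 min and 0.0615 min⁻¹ around 1.92 min. A straight line through these two gains reaches zero at 2.29 min; I call this the crossing time, the moment at which the net gain of X changes sign, the t_max of an intermediate. It is a reading, and it assumes that the gain keeps falling along that line. It lies 0.290 min later than the asked time, so, taking the percentage curve of X in the flask to run like those of the two runs, I expected X in the flask to be still rising at the asked time; that gives a sign and no value of c(X).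

The flask gives c(X) = 0.440 M, c(Z) = 0.0223 M and c(L) = 0.165 M.

    E → X (k = 0.0170 s⁻¹)
    2 E ⇌ Z (K = 0.440 L mol⁻¹, k = 0.0150 L mol⁻¹ s⁻¹)
    X → L (k = 0.00470 s⁻¹)
    E ⇌ Q (K = 0.860, k = 0.760 s⁻¹)

At 2.00 min the flask still makes X 1.46 times as fast as it uses it up, each step taken net, down from 4.16 at 0.745 min, so c(X) in the flask is still rising at that time, which lies before the crossing time 2.29 min read from the runs, while E and Q together still hold 33.7% of the charge. The flask left until 8.0 min, read later than that crossing time, has c(X) down to 0.198 M and c(L) up to 0.766 M.

All runs are simulated with made-up constants, and the scatter is random.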